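(All runs are calculated for an exercise; noise was put on by code.)

The question for this flask was what stops it by 15 d and how its products divide, so I turned it round and asked what would have to hold for the partner not to give out first.

the same everywhere: precatalyst 10 µM

|  | left-handed substrate | right-handed substrate | partner | remark | time |
|---|---|---|---|---|---|
| Sunday's | 10 mM | 10 mM | 30 mM (fed, over 30 h) | run made earlier |  |
| Wednesday's | 40 mM | 40 mM | 30 mM (fed, over 30 h) | run made earlier |  |
| flask | 20 mM | 20 mM | 30.0 mM (fed, over 30 h) |  | 15 d |

| run | time / d | left-handed product / % | right-handed product / % | right-handed substrate / % |
|---|---|---|---|---|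
| Sunday's | 4.00 | 48.6 | 52.0 | 0 |
| Sunday's | 8.00 | 50.2 | 50.2 | 0 |
| Sunday's | 10.0 | 48.2 | 50.7 | 0 |
| Sunday's | 15.0 | 50.7 | 50.9 | 0 |
| Sunday's | 20.0 | 48.1 | 50.6 | 0 |
| Wednesday's | 1.67 | 27.7 | 9.3 | 43.9 |
| Wednesday's | 5.00 | 28.1 | 8.5 | 41.2 |
| Wednesday's | 8.00 | 28.7 | 9.1 | 42.7 |
| Wednesday's | 12.0 | 28.8 | 7.7 | 40.9 |
| Wednesday's | 20.0 | 29.4 | 10.0 | 40.9 |

(readings scatter by 1 percentage point)

- free catalyst is single-handed; left-handed substrate and right-handed substrate are mirror images of each other, charged as a racemate, each of them at the stated concentration
- candidate steps: free catalyst + left-handed substrate <-> catalyst intermediate A; free catalyst + right-handed substrate <-> catalyst intermediate B; partner + catalyst intermediate A -> free catalyst + left-handed product; partner + catalyst intermediate B -> free catalyst + right-handed product; precatalyst -> free catalyst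
- the reaction counts as stopped when no species that holds the left-handed substrate and right-handed substrate together changes by six tenths of a point or more over the second half of the time

- the state of affairs at 15 d: stopped, and by what, or still going (no working catalyst is left / forward and back rates have come level / all of the left-handed substrate has reacted / it is still moving / the partner has run out first)
- amount of left-handed product at 15 d, in percent of the left-handed substrate and right-handed substrate together charged
- amount of right-handed product at 15 d, in percent of the left-handed substrate and right-handed substrate together charged
- amount of right-handed substrate at 15 d, in percent of the left-handed substrate and right-handed substrate together charged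
- amount of left-handed product if the flask were left three thousand times as long, in percent of the left-handed substrate and right-handed substrate together charged

Each product in the candidate steps takes one partner, so the most product the partner can pay for, in percent of the substrates charged, is the partner charge over the two substrate charges together, 75.0% in this flask; I called this the partner ceiling F. For the substrates to give out before the partner, F had to stand above 100%. Sunday's run stood there, at 150%, and its right-handed substrate read 0% by 4.00 d. Wednesday's run stood at 37.5%; its products together read 37.0% at 1.67 d and 37.8% at 8.00 d, level within the scatter, with right-handed substrate still reading 42.7%. That second sum is about 30.2 mM of product from the same precatalyst charge, and this flask's ceiling asks for no more. This flask stood 25 percentage points short of that mark, so I committed to the partner as limiting reagent and to products summing to F.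

The forecast said the partner has run out first, with left-handed product 48.2%, right-handed product 26.8% and right-handed substrate 23.2%, and 48.2% of left-handed product after the long wait, since “waiting longer changes nothing”.

The simulation gave the partner has run out first, with 48.0%, 27.0%, 23.0% and 48.0% in the same order.

    free catalyst + left-handed substrate ⇌ catalyst intermediate A (K = 17.5 M⁻¹, k = 4860 M⁻¹ min⁻¹)
    free catalyst + right-handed substrate ⇌ catalyst intermediate B (K = 77.0 M⁻¹, k = 11700 M⁻¹ min⁻¹)
    partner + catalyst intermediate A → free catalyst + left-handed product (k = 3010 M⁻¹ min⁻¹)
    partner + catalyst intermediate B → free catalyst + right-handed product (k = 159 M⁻¹ min⁻¹)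
    precatalyst → free catalyst (k = 0.00449 min⁻¹)

This flask's products came to 75.0%, at its ceiling F of 75.0%. The neighbour flask with 12 mM of partner has a ceiling of 30.0%, and its products came to 30.0%. This flask had come to rest before the asked time: its partner already read 0% at 7.50 d, with right-handed substrate at 23.0% and still at 23.0% at 15.0 d. Left until 150 d, it holds 48.0% of left-handed product, 27.0% of right-handed product and 23.0% of right-handed substrate, a change in left-handed product of 0 points.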